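**Assumption:** Pyronaamidine has no stereocentre, so no enantiocontrol is needed. The biogenesis is taken to be amidino transfer to an amino-acid/arylacetate-derived α-(methylamino) ketone with cyclodehydration, benzylation of the electron-rich C5, and condensation with a 1-methylparabanic acid unit. The Boc-sarcosine Weinreb amide and 1-methylparabanic acid are taken as catalogue compounds.

**Retrosynthetic overview**
1. Pyronaamidine ⇒ (exocyclic amidine C–N) fully substituted 2-aminoimidazole + intact 1-methylparabanic acid, attached last.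
2. 2-Aminoimidazole ⇒ (C5–CH2 bond) C5-unsubstituted 2-amino-4-(4-methoxybenzyl)-1-methylimidazole + the ortho-quinone methide from 2-hydroxy-3,4-dimethoxybenzyl alcohol.
3. Imidazole ring ⇒ amidino transfer from cyanamide to a sarcosine-derived α-(methylamino) ketone and cyclodehydration; ring formation and C5 benzylation run in one flask.
4. α-Aminoketone ⇒ Boc-sarcosine Weinreb amide + 4-methoxybenzyl Grignard reagent.
5. Ring order: the imidazole is the only ring constructed (first); the dehydrohydantoin ring is introduced preformed (last); both arenes come from commercial materials.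

**Route**

Step 1
Reactants: 1 tert-butyl N-{2-[methoxy(methyl)amino]-2-oxoethyl}-N-methylcarbamate (Boc-sarcosine Weinreb amide); 2 4-methoxybenzylmagnesium chloride (0.25 M in THF)
Product: 3 tert-butyl N-[3-(4-methoxyphenyl)-2-oxopropyl]-N-methylcarbamate
Conditions: 2 (1.5 equiv), THF, 0 °C, 2 h; cold 1 M HCl quench
Reagents that add atoms: none
Why: Weinreb ketone synthesis, in which the chelated tetrahedral magnesium adduct survives until the quench, so the benzyl Grignard adds once and the acidic benzylic ketone is released only on work-up; no stereocentre is formed.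

Step 2
Reactants: 4 2-hydroxy-3,4-dimethoxybenzaldehyde
Product: 5 6-(hydroxymethyl)-2,3-dimethoxyphenol (2-hydroxy-3,4-dimethoxybenzyl alcohol)
Conditions: NaBH4 (1 equiv), MeOH, 0 °C, 30 min; sat. NH4Cl, EtOAc extraction; used crude at once
Reagents that add atoms: none
Why: Borohydride reduction of the aryl aldehyde gives the salicyl-type alcohol that serves as ortho-quinone methide precursor, kept away from acid and silica because the 2-hydroxy/4-methoxy-activated benzylic alcohol ionises easily; no stereocentre is formed.

Step 3
Reactants: 3 tert-butyl N-[3-(4-methoxyphenyl)-2-oxopropyl]-N-methylcarbamate; 5 6-(hydroxymethyl)-2,3-dimethoxyphenol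
Product: 9 6-{[2-amino-4-(4-methoxybenzyl)-1-methyl-1H-imidazol-5-yl]methyl}-2,3-dimethoxyphenol, via aminoketone hydrochloride 6 (not isolated), via 2-aminoimidazole 7 (not isolated), via ortho-quinone methide 8 (not isolated)
Conditions: (i) 4 M HCl/dioxane, rt, 1 h, evaporate; (ii) H2NCN (1.5 equiv), H2O–EtOH 4:1, pH 4.5 (NaOH), 90 °C, 3 h; (iii) NaOH to pH 6.5, 5 (1.5 equiv, added over 2 h), 90 °C, 6 h; then NaOH to pH 10, extraction
Reagents that add atoms: cyanamide, NC#N
Why: Proposed new method: Boc loss gives the aminoketone salt, whose secondary amine adds to cyanamide and whose N-methylguanidine then cyclodehydrates onto the ketone (Lawson-type 2-aminoimidazole synthesis, placing N-methyl next to the free C5), after which C5, the only open ring carbon and the terminus of the vinylogous guanidine H2N–C2=N3–C4=C5, captures the ortho-quinone methide released thermally from the alcohol, N-adducts being reversible and the C–C adduct not; the closest known reactions are Friedel–Crafts alkylation of indoles and enamines by ortho-quinone methides from o-hydroxybenzyl alcohols and C-hydroxyalkylation of 2-aminoimidazoles by aldehydes; no stereocentre is formed.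

Step 4
Reactants: 9 6-{[2-amino-4-(4-methoxybenzyl)-1-methyl-1H-imidazol-5-yl]methyl}-2,3-dimethoxyphenol; 10 1-methylimidazolidine-2,4,5-trione (1-methylparabanic acid)
Product: 12 pyronaamidine, 4-({5-[(2-hydroxy-3,4-dimethoxyphenyl)methyl]-4-[(4-methoxyphenyl)methyl]-1-methyl-1H-imidazol-2-yl}amino)-1-methyl-1H-imidazole-2,5-dione, via O-silyl imidate 11 (not isolated)
Conditions: 10 (1.5 equiv), BSA (1.6 equiv), MeCN, reflux, 1 h; concentrate; add 9, PhMe, 110 °C, 12 h; MeOH quench
Reagents that add atoms: none
Why: Amidine-forming addition–elimination, in which the exocyclic 2-amino group displaces the silyloxy group at C4 of the silylated trione (the C5 carbonyl next to N-methyl and the urea C2 are less electrophilic), the established way of converting naamine-type 2-aminoimidazoles into naamidines, with the free phenol tolerated; no stereocentre is formed.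

**Compound list**
1 | tert-butyl N-{2-[methoxy(methyl)amino]-2-oxoethyl}-N-methylcarbamate | CON(C)C(=O)CN(C)C(=O)OC(C)(C)C | starting material
2 | 4-methoxybenzylmagnesium chloride | COc1ccc(C[Mg]Cl)cc1 | starting material
3 | tert-butyl N-[3-(4-methoxyphenyl)-2-oxopropyl]-N-methylcarbamate | COc1ccc(CC(=O)CN(C)C(=O)OC(C)(C)C)cc1 | intermediate
4 | 2-hydroxy-3,4-dimethoxybenzaldehyde | COc1ccc(C=O)c(O)c1OC | starting material
5 | 6-(hydroxymethyl)-2,3-dimethoxyphenol | COc1ccc(CO)c(O)c1OC | intermediate
6 | 1-(4-methoxyphenyl)-3-(methylamino)propan-2-one hydrochloride | CNCC(=O)Cc1ccc(OC)cc1.Cl | intermediate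
7 | 4-(4-methoxybenzyl)-1-methyl-1H-imidazol-2-amine | COc1ccc(Cc2cn(C)c(N)n2)cc1 | intermediate
8 | 2,3-dimethoxy-6-methylidenecyclohexa-2,4-dien-1-one | C=C1C=CC(OC)=C(OC)C1=O | intermediate
9 | 6-{[2-amino-4-(4-methoxybenzyl)-1-methyl-1H-imidazol-5-yl]methyl}-2,3-dimethoxyphenol | COc1ccc(Cc2nc(N)n(C)c2Cc2ccc(OC)c(OC)c2O)cc1 | intermediate
10 | 1-methylimidazolidine-2,4,5-trione | CN1C(=O)NC(=O)C1=O | starting material
11 | 1-methyl-4-[(trimethylsilyl)oxy]-1H-imidazole-2,5-dione | CN1C(=O)N=C(O[Si](C)(C)C)C1=O | intermediate
12 | pyronaamidine | COc1ccc(Cc2nc(NC3=NC(=O)N(C)C3=O)n(C)c2Cc2ccc(OC)c(OC)c2O)cc1 | target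

**Totals**
Total step count: 4. Longest linear sequence: 3 (Steps 1, 3, 4).

**Steps most likely to fail, with fallbacks**

Step 3. The quinone methide may oligomerise with the phenol ring of 5, or stay on nitrogen, before it finds C5 of the mostly protonated aminoimidazole. The fallback sets out from 3: stages (i) and (ii) alone are run and 7 is isolated as the free base. Compound 7 is then hydroxyalkylated at C5 by aldehyde 4 (MeOH, 50 °C) to the racemic carbinol (2-amino-4-(4-methoxybenzyl)-1-methyl-1H-imidazol-5-yl)(2-hydroxy-3,4-dimethoxyphenyl)methanol F1. Its doubly activated benzylic C–O bond is removed by ionic hydrogenation (Et3SiH, TFA, CH2Cl2, 0 °C to rt), and the route is rejoined at 9. This replaces the redox-neutral quinone methide alkylation by an aldehyde-level C–C bond formation followed by a separate reduction, and no longer needs 5.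

Step 1. The 4-methoxybenzyl Grignard reagent is prone to Wurtz homocoupling and can enolise rather than add. The fallback sets out from 1 and avoids the benzylic organometallic: the lithium enolate of methyl (4-methoxyphenyl)acetate (2 equiv, LDA, THF, −78 °C) is acylated by 1 to give the racemic β-keto ester methyl 4-[(tert-butoxycarbonyl)(methyl)amino]-2-(4-methoxyphenyl)-3-oxobutanoate F2. Heating F2 in 6 M HCl at 90 °C hydrolyses the ester, decarboxylates and removes Boc in one operation. The route is rejoined at 6, which enters Step 3 at stage (ii).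

Step 4. The hindered, weakly nucleophilic 2-amino group may convert poorly or attack the wrong carbonyl. The fallback sets out from 9 and builds the dehydrohydantoin ring on the amine instead of condensing the preformed trione. Amidine formation with ethyl 2-ethoxy-2-iminoacetate (EtOH, cat. AcOH, 60 °C) gives ethyl 2-({5-[(2-hydroxy-3,4-dimethoxyphenyl)methyl]-4-[(4-methoxyphenyl)methyl]-1-methyl-1H-imidazol-2-yl}amino)-2-iminoacetate F3. N-Methyl-1H-imidazole-1-carboxamide (a methyl isocyanate surrogate; Et3N, MeCN) carbamoylates the unsubstituted amidine nitrogen to give the N-(methylcarbamoyl)amidine ester F4. Its NHMe closes onto the ester (DBU, rt) to form the 1-methylimidazole-2,5-dione ring, and the route is rejoined at 12.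

**Further compounds**
F1 | step 3 | (2-amino-4-(4-methoxybenzyl)-1-methyl-1H-imidazol-5-yl)(2-hydroxy-3,4-dimethoxyphenyl)methanol (racemic) | COc1ccc(Cc2nc(N)n(C)c2C(O)c2ccc(OC)c(OC)c2O)cc1
F2 | step 1 | methyl 4-[(tert-butoxycarbonyl)(methyl)amino]-2-(4-methoxyphenyl)-3-oxobutanoate (racemic) | COC(=O)C(c1ccc(OC)cc1)C(=O)CN(C)C(=O)OC(C)(C)C
F3 | step 4 | ethyl 2-({5-[(2-hydroxy-3,4-dimethoxyphenyl)methyl]-4-[(4-methoxyphenyl)methyl]-1-methyl-1H-imidazol-2-yl}amino)-2-iminoacetate | CCOC(=O)C(=N)Nc1nc(Cc2ccc(OC)cc2)c(Cc2ccc(OC)c(OC)c2O)n1C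
F4 | step 4 | ethyl 2-({5-[(2-hydroxy-3,4-dimethoxyphenyl)methyl]-4-[(4-methoxyphenyl)methyl]-1-methyl-1H-imidazol-2-yl}amino)-2-[(methylcarbamoyl)imino]acetate | CCOC(=O)C(=NC(=O)NC)Nc1nc(Cc2ccc(OC)cc2)c(Cc2ccc(OC)c(OC)c2O)n1C
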